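**Plan**
- Retrosynthesis: the eighteen hydroxyls are traced back to sixteen methyl ethers plus a free B3/B4 catechol. The B3 hydroxyl comes from a salicylate ester (reduction, Dakin oxidation), and ring B is cut at B5–B6 and B2–B3.
- Enabling feature: ring B carries two different aryloxy groups meta to each other, the ring A oxygen on B1 and the ring C oxygen on B5, with B4–OH and B3 beside B5. Opened up, B6–B1–B2 is a malonaldehyde bis(acetal) with the ring A ether on its central carbon, and B5–B4–B3 plus the ester carbon is an acetoacetate with the ring C ether on its terminal carbon.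
- The ring C–G chain is cut at its four diaryl ethers (F5–O–G1, E2–O–F1, D4–O–E1, C2–O–D1). Each is made by copper-catalysed arylation of a phenol with a bromobenzaldehyde, whose formyl group is then exchanged for the next phenolic oxygen by Baeyer–Villiger oxidation.
- Forward order: G → F → E → D → C in four arylation/oxidation rounds; acetoacetate and bis(silyloxy)diene on the C1 oxygen; ring B built de novo in the step that also brings in ring A; ester-to-hydroxyl exchange; global demethylation.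
- Stereochemistry: the target has no stereocentre. Enol ether and diene geometries and the transient sp3 centres of the ring closure are erased on aromatisation.

Key step: step 16

Remark on labels: rings are lettered A (2,4,6-trihydroxyphenyl end) to G (3,4,5-trihydroxyphenyl end), with ethers A1–O–B1, B5–O–C1, C2–O–D1, D4–O–E1, E2–O–F1, F5–O–G1.
Abbreviation: Ar5 = 2-(4-{2-[3,4-dimethoxy-5-(3,4,5-trimethoxyphenoxy)phenoxy]-3,4,5-trimethoxyphenoxy}-3,5-dimethoxyphenoxy)-3,4,5-trimethoxyphenyl, the aryl group of phenol 17 (rings C to G, bonded through C1).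
Assumption: the double-bond geometries written for 20, 21, 25 and 28 are those expected to predominate, and 28 and 29 are diastereomer mixtures; none of this affects the outcome.

Step 1
Reactants: 1 3,4,5-trimethoxyphenol; 2 3-bromo-4,5-dimethoxybenzaldehyde
Product: 3 3,4-dimethoxy-5-(3,4,5-trimethoxyphenoxy)benzaldehyde
Conditions: CuI (10 mol%), picolinic acid (20 mol%), K3PO4, DMSO, 90 °C
Reagents that add atoms: none
Why: Ullmann-type copper-catalysed C–O coupling of an unhindered phenol with an aryl bromide that has one ortho methoxy group and a meta formyl group should form the F5–O–G1 ether without difficulty.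

Step 2
Reactants: 3 3,4-dimethoxy-5-(3,4,5-trimethoxyphenoxy)benzaldehyde
Product: 5 3,4-dimethoxy-5-(3,4,5-trimethoxyphenoxy)phenol, via aryl formate 4 (not isolated)
Conditions: mCPBA, CH2Cl2, 0 °C → rt; then K2CO3 (cat.), MeOH, rt
Reagents that add atoms: mCPBA (3-chloroperbenzoic acid), OOC(=O)c1cccc(Cl)c1
Why: Baeyer–Villiger oxidation of a benzaldehyde with a para methoxy group should proceed by aryl migration to the formate, which mild methanolysis cleaves, so the formyl carbon F1 ends up bearing the F1 oxygen.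

Step 3
Reactants: 6 3,4,5-trimethoxybenzaldehyde
Product: 7 2-bromo-3,4,5-trimethoxybenzaldehyde
Conditions: NBS, CHCl3, reflux
Reagents that add atoms: N-bromosuccinimide, O=C1CCC(=O)N1Br
Why: Electrophilic aromatic bromination can only occur at the two equivalent free positions ortho to the formyl group, so a single monobromide is expected.

Step 4
Reactants: 5 3,4-dimethoxy-5-(3,4,5-trimethoxyphenoxy)phenol; 7 2-bromo-3,4,5-trimethoxybenzaldehyde
Product: 8 2-[3,4-dimethoxy-5-(3,4,5-trimethoxyphenoxy)phenoxy]-3,4,5-trimethoxybenzaldehyde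
Conditions: CuI (10 mol%), picolinic acid (20 mol%), K3PO4, DMSO, 90 °C
Reagents that add atoms: none
Why: Ullmann-type coupling in which the bromide is activated by its ortho formyl group and the phenol has two free ortho positions should form the E2–O–F1 ether.

Step 5
Reactants: 8 2-[3,4-dimethoxy-5-(3,4,5-trimethoxyphenoxy)phenoxy]-3,4,5-trimethoxybenzaldehyde
Product: 10 2-[3,4-dimethoxy-5-(3,4,5-trimethoxyphenoxy)phenoxy]-3,4,5-trimethoxyphenol, via aryl formate 9 (not isolated)
Conditions: mCPBA, CH2Cl2, 0 °C → rt; then K2CO3 (cat.), MeOH, rt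
Reagents that add atoms: mCPBA (3-chloroperbenzoic acid), OOC(=O)c1cccc(Cl)c1
Why: Baeyer–Villiger oxidation, favoured by the ortho aryloxy and para methoxy donors, should place the free hydroxyl on E1 next to the new ether.

Step 6
Reactants: 10 2-[3,4-dimethoxy-5-(3,4,5-trimethoxyphenoxy)phenoxy]-3,4,5-trimethoxyphenol; 11 4-bromo-3,5-dimethoxybenzaldehyde
Product: 12 4-{2-[3,4-dimethoxy-5-(3,4,5-trimethoxyphenoxy)phenoxy]-3,4,5-trimethoxyphenoxy}-3,5-dimethoxybenzaldehyde
Conditions: CuI (20 mol%), picolinic acid (40 mol%), K3PO4, DMSO, 110 °C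
Reagents that add atoms: none
Why: Ullmann-type coupling of a mono-ortho-substituted phenol with a bromide flanked by two methoxy groups is the most hindered coupling of the route, but the para formyl group and a ligand system developed for hindered diaryl ethers should allow the D4–O–E1 ether to form.

Step 7
Reactants: 12 4-{2-[3,4-dimethoxy-5-(3,4,5-trimethoxyphenoxy)phenoxy]-3,4,5-trimethoxyphenoxy}-3,5-dimethoxybenzaldehyde
Product: 14 4-{2-[3,4-dimethoxy-5-(3,4,5-trimethoxyphenoxy)phenoxy]-3,4,5-trimethoxyphenoxy}-3,5-dimethoxyphenol, via aryl formate 13 (not isolated)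
Conditions: mCPBA, CH2Cl2, 0 °C → rt; then K2CO3 (cat.), MeOH, rt
Reagents that add atoms: mCPBA (3-chloroperbenzoic acid), OOC(=O)c1cccc(Cl)c1
Why: Baeyer–Villiger oxidation with aryl migration supported by the para aryloxy group should turn the D1 formyl group into the unhindered D1 hydroxyl.

Step 8
Reactants: 14 4-{2-[3,4-dimethoxy-5-(3,4,5-trimethoxyphenoxy)phenoxy]-3,4,5-trimethoxyphenoxy}-3,5-dimethoxyphenol; 7 2-bromo-3,4,5-trimethoxybenzaldehyde
Product: 15 2-(4-{2-[3,4-dimethoxy-5-(3,4,5-trimethoxyphenoxy)phenoxy]-3,4,5-trimethoxyphenoxy}-3,5-dimethoxyphenoxy)-3,4,5-trimethoxybenzaldehyde (Ar5–CHO)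
Conditions: CuI (10 mol%), picolinic acid (20 mol%), K3PO4, DMSO, 90 °C
Reagents that add atoms: none
Why: The same Ullmann-type coupling as in step 4, again with an ortho-formyl-activated bromide and a phenol free at both ortho positions, should form the C2–O–D1 ether.

Step 9
Reactants: 15 Ar5–CHO
Product: 17 2-(4-{2-[3,4-dimethoxy-5-(3,4,5-trimethoxyphenoxy)phenoxy]-3,4,5-trimethoxyphenoxy}-3,5-dimethoxyphenoxy)-3,4,5-trimethoxyphenol (Ar5–OH), via aryl formate 16 (not isolated)
Conditions: mCPBA, CH2Cl2, 0 °C → rt; then K2CO3 (cat.), MeOH, rt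
Reagents that add atoms: mCPBA (3-chloroperbenzoic acid), OOC(=O)c1cccc(Cl)c1
Why: Baeyer–Villiger oxidation as in step 5 should give the C1 hydroxyl that will become the B5–O–C1 ether oxygen.

Step 10
Reactants: 17 Ar5–OH; 18 methyl 4-chloroacetoacetate
Product: 19 methyl 3-oxo-4-(Ar5-oxy)butanoate
Conditions: NaH (2.5 equiv.), THF, 0 °C → reflux; then aq. HCl
Reagents that add atoms: none
Why: Williamson-type O-alkylation at C4 of the chloro ketoester, which is held as its sodium enolate so that it does not self-condense, is the standard entry to 4-aryloxyacetoacetates.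

Step 11
Reactants: 19 methyl 3-oxo-4-(Ar5-oxy)butanoate
Product: 20 methyl (2Z)-4-(Ar5-oxy)-3-(trimethylsilyloxy)but-2-enoate
Conditions: Me3SiCl, Et3N, toluene, rt; filtered under argon
Reagents that add atoms: chlorotrimethylsilane, C[Si](C)(C)Cl
Why: Silyl enol ether formation by O-silylation of the enolised β-ketoester under amine base should give the Z enoate derived from the chelated enol.

Step 12
Reactants: 20 methyl (2Z)-4-(Ar5-oxy)-3-(trimethylsilyloxy)but-2-enoate
Product: 21 (1Z,3Z)-1-methoxy-4-(Ar5-oxy)-1,3-bis(trimethylsilyloxy)buta-1,3-diene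
Conditions: LDA, THF, −78 °C; Me3SiCl, −78 → 20 °C; used crude
Reagents that add atoms: chlorotrimethylsilane, C[Si](C)(C)Cl
Why: Kinetic γ-deprotonation of the silyl enol ether and O-silylation of the resulting dienolate is the standard preparation of 1,3-bis(silyloxy)-1,3-dienes, and the other functional groups are only aryl ethers.

Step 13
Reactants: 22 2,4,6-trimethoxyphenol; 23 bromoacetaldehyde dimethyl acetal
Product: 24 2-(2,2-dimethoxyethoxy)-1,3,5-trimethoxybenzene
Conditions: K2CO3, KI (cat.), DMF, 120 °C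
Reagents that add atoms: none
Why: Williamson ether synthesis at a primary bromide with iodide catalysis should make the ether to the hindered ring A oxygen by alkylation and not by arylation.

Step 14
Reactants: 24 2-(2,2-dimethoxyethoxy)-1,3,5-trimethoxybenzene
Product: 25 1,3,5-trimethoxy-2-[(Z)-2-methoxyethenyloxy]benzene
Conditions: Me3SiOTf, iPr2NEt, CH2Cl2, −20 °C → rt
Reagents that add atoms: none
Why: Acetal-to-enol ether elimination, in which the silyl triflate ionises the acetal and the amine removes the α-proton of the oxocarbenium ion, should give the 1,2-dioxygenated alkene while the base suppresses Friedel–Crafts attack by ring A.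

Step 15
Reactants: 25 1,3,5-trimethoxy-2-[(Z)-2-methoxyethenyloxy]benzene; 26 trimethyl orthoformate
Product: 27 1,1,3,3-tetramethoxy-2-(2,4,6-trimethoxyphenoxy)propane
Conditions: BF3·OEt2 (cat.), CH2Cl2, −20 °C → rt
Reagents that add atoms: none
Why: Lewis acid-catalysed addition of an orthoformate to an enol ether is the classical route to malonaldehyde bis(acetals), and the dimethoxycarbenium ion should attack the aryloxy-bearing carbon because the resulting cation then sits next to the better donor methoxy group.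

Step 16
Reactants: 21 (1Z,3Z)-1-methoxy-4-(Ar5-oxy)-1,3-bis(trimethylsilyloxy)buta-1,3-diene; 27 1,1,3,3-tetramethoxy-2-(2,4,6-trimethoxyphenoxy)propane (1.5 equiv.)
Product: 30 methyl 2-hydroxy-3-(Ar5-oxy)-5-(2,4,6-trimethoxyphenoxy)benzoate, via open-chain adduct 28 (not isolated), via cyclohexanone 29 (not isolated)
Conditions: Me3SiOTf (0.3 equiv.), 4 Å molecular sieves, CH2Cl2, −78 → 20 °C; then 10% aq. HCl
Reagents that add atoms: none
Why: Me3SiOTf ionises one acetal of 27 to an oxocarbenium ion, and the terminal carbon of diene 21 (future B5) adds to it in a vinylogous Mukaiyama aldol-type step that forms B5–B6 and gives 28. Ionisation of the second acetal is followed by attack of the central carbon of the remaining silyl enol ether (future B3), a 6-(enolendo)-exo-trig closure that forms B2–B3 and gives 29, after which two β-eliminations of methanol and enolisation aromatise ring B as the salicylate. The closest known reaction type is the Lewis acid-mediated formal (3+3) cyclocondensation of 1,3-bis(silyloxy)-1,3-dienes, 4-aryloxy dienes included, with 1,1,3,3-tetraalkoxypropanes. No stereocentre survives, so the diastereomer mixtures 28 and 29 converge on one arene. The regiochemistry needs the diene terminus to react first, which its higher nucleophilicity secures, and because the bis(acetal) is symmetric either acetal leads to the same ring, with the two aryloxy groups meta and the hydroxyl between the ring C ether and the ester. Loss of methanol in preference to aryloxide rests on the two methoxy groups lying β to the carbonyl groups while the ring A oxygen is γ, and the silyl enol ethers are far more nucleophilic than the electron-rich arenes, so they should capture the oxocarbenium ions first.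

Step 17
Reactants: 30 methyl 2-hydroxy-3-(Ar5-oxy)-5-(2,4,6-trimethoxyphenoxy)benzoate
Product: 31 2-(hydroxymethyl)-6-(Ar5-oxy)-4-(2,4,6-trimethoxyphenoxy)phenol
Conditions: LiAlH4, THF, 0 °C; aqueous work-up
Reagents that add atoms: none
Why: Hydride reduction of the ester to the primary alcohol should proceed with the phenol carried as its aluminate, and the low temperature avoids benzylic hydrogenolysis through an ortho-quinone methide.

Step 18
Reactants: 31 2-(hydroxymethyl)-6-(Ar5-oxy)-4-(2,4,6-trimethoxyphenoxy)phenol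
Product: 32 2-hydroxy-3-(Ar5-oxy)-5-(2,4,6-trimethoxyphenoxy)benzaldehyde
Conditions: MnO2, CH2Cl2, rt
Reagents that add atoms: none
Why: Benzylic alcohol oxidation with MnO2 stops at the aldehyde and should leave the phenol and the aryl ethers untouched, giving the salicylaldehyde needed for the Dakin reaction.

Step 19
Reactants: 32 2-hydroxy-3-(Ar5-oxy)-5-(2,4,6-trimethoxyphenoxy)benzaldehyde
Product: 34 3-(Ar5-oxy)-5-(2,4,6-trimethoxyphenoxy)benzene-1,2-diol, via aryl formate 33 (not isolated)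
Conditions: 30% H2O2 (1.1 equiv.), NaOH, THF/H2O, 0 °C, argon; then dilute HCl
Reagents that add atoms: hydrogen peroxide, OO
Why: Dakin oxidation of the ortho-hydroxybenzaldehyde (hydroperoxide addition, aryl migration, in situ hydrolysis of the formate) should exchange the B3 carbon substituent for the B3 hydroxyl.

Step 20
Reactants: 34 3-(Ar5-oxy)-5-(2,4,6-trimethoxyphenoxy)benzene-1,2-diol
Product: 35 CNP0137585.0, 2-{3-[2-(4-{2-[3,4-dihydroxy-5-(3,4,5-trihydroxyphenoxy)phenoxy]-3,4,5-trihydroxyphenoxy}-3,5-dihydroxyphenoxy)-3,4,5-trihydroxyphenoxy]-4,5-dihydroxyphenoxy}benzene-1,3,5-triol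
Conditions: BBr3 (excess), CH2Cl2, −78 °C → rt; then H2O, argon
Reagents that add atoms: none
Why: Lewis acid-mediated aryl methyl ether cleavage with BBr3 (borane–ether adduct, bromide attack at methyl) should remove all sixteen methyl groups while the six diaryl ethers, which lack an sp3 carbon on oxygen, stay intact.

**Compound list**
1 | 3,4,5-trimethoxyphenol | COc1cc(O)cc(OC)c1OC | starting material
2 | 3-bromo-4,5-dimethoxybenzaldehyde | COc1cc(C=O)cc(Br)c1OC | starting material
3 | 3,4-dimethoxy-5-(3,4,5-trimethoxyphenoxy)benzaldehyde (ring F–G aldehyde) | COc1cc(C=O)cc(Oc2cc(OC)c(OC)c(OC)c2)c1OC | intermediate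
4 | 3,4-dimethoxy-5-(3,4,5-trimethoxyphenoxy)phenyl formate | COc1cc(OC=O)cc(Oc2cc(OC)c(OC)c(OC)c2)c1OC | intermediate (not isolated)
5 | 3,4-dimethoxy-5-(3,4,5-trimethoxyphenoxy)phenol (ring F–G phenol) | COc1cc(O)cc(Oc2cc(OC)c(OC)c(OC)c2)c1OC | intermediate
6 | 3,4,5-trimethoxybenzaldehyde | COc1cc(C=O)cc(OC)c1OC | starting material
7 | 2-bromo-3,4,5-trimethoxybenzaldehyde | COc1cc(C=O)c(Br)c(OC)c1OC | intermediate
8 | 2-[3,4-dimethoxy-5-(3,4,5-trimethoxyphenoxy)phenoxy]-3,4,5-trimethoxybenzaldehyde (ring E–G aldehyde) | COc1cc(C=O)c(Oc2cc(OC)c(OC)c(Oc3cc(OC)c(OC)c(OC)c3)c2)c(OC)c1OC | intermediate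
9 | 2-[3,4-dimethoxy-5-(3,4,5-trimethoxyphenoxy)phenoxy]-3,4,5-trimethoxyphenyl formate | COc1cc(OC=O)c(Oc2cc(OC)c(OC)c(Oc3cc(OC)c(OC)c(OC)c3)c2)c(OC)c1OC | intermediate (not isolated)
10 | 2-[3,4-dimethoxy-5-(3,4,5-trimethoxyphenoxy)phenoxy]-3,4,5-trimethoxyphenol (ring E–G phenol) | COc1cc(O)c(Oc2cc(OC)c(OC)c(Oc3cc(OC)c(OC)c(OC)c3)c2)c(OC)c1OC | intermediate
11 | 4-bromo-3,5-dimethoxybenzaldehyde | COc1cc(C=O)cc(OC)c1Br | starting material
12 | 4-{2-[3,4-dimethoxy-5-(3,4,5-trimethoxyphenoxy)phenoxy]-3,4,5-trimethoxyphenoxy}-3,5-dimethoxybenzaldehyde (ring D–G aldehyde) | COc1cc(C=O)cc(OC)c1Oc2cc(OC)c(OC)c(OC)c2Oc3cc(OC)c(OC)c(Oc4cc(OC)c(OC)c(OC)c4)c3 | intermediate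
13 | 4-{2-[3,4-dimethoxy-5-(3,4,5-trimethoxyphenoxy)phenoxy]-3,4,5-trimethoxyphenoxy}-3,5-dimethoxyphenyl formate | COc1cc(OC=O)cc(OC)c1Oc2cc(OC)c(OC)c(OC)c2Oc3cc(OC)c(OC)c(Oc4cc(OC)c(OC)c(OC)c4)c3 | intermediate (not isolated)
14 | 4-{2-[3,4-dimethoxy-5-(3,4,5-trimethoxyphenoxy)phenoxy]-3,4,5-trimethoxyphenoxy}-3,5-dimethoxyphenol (ring D–G phenol) | COc1cc(O)cc(OC)c1Oc2cc(OC)c(OC)c(OC)c2Oc3cc(OC)c(OC)c(Oc4cc(OC)c(OC)c(OC)c4)c3 | intermediate
15 | 2-(4-{2-[3,4-dimethoxy-5-(3,4,5-trimethoxyphenoxy)phenoxy]-3,4,5-trimethoxyphenoxy}-3,5-dimethoxyphenoxy)-3,4,5-trimethoxybenzaldehyde (Ar5–CHO) | COc1cc(C=O)c(Oc2cc(OC)c(Oc3cc(OC)c(OC)c(OC)c3Oc4cc(OC)c(OC)c(Oc5cc(OC)c(OC)c(OC)c5)c4)c(OC)c2)c(OC)c1OC | intermediate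
16 | Ar5 formate, the formate ester of phenol 17 | COc1cc(OC=O)c(Oc2cc(OC)c(Oc3cc(OC)c(OC)c(OC)c3Oc4cc(OC)c(OC)c(Oc5cc(OC)c(OC)c(OC)c5)c4)c(OC)c2)c(OC)c1OC | intermediate (not isolated)
17 | 2-(4-{2-[3,4-dimethoxy-5-(3,4,5-trimethoxyphenoxy)phenoxy]-3,4,5-trimethoxyphenoxy}-3,5-dimethoxyphenoxy)-3,4,5-trimethoxyphenol (Ar5–OH) | COc1cc(O)c(Oc2cc(OC)c(Oc3cc(OC)c(OC)c(OC)c3Oc4cc(OC)c(OC)c(Oc5cc(OC)c(OC)c(OC)c5)c4)c(OC)c2)c(OC)c1OC | intermediate
18 | methyl 4-chloroacetoacetate | COC(=O)CC(=O)CCl | starting material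
19 | methyl 3-oxo-4-(Ar5-oxy)butanoate | COC(=O)CC(=O)COc1cc(OC)c(OC)c(OC)c1Oc2cc(OC)c(Oc3cc(OC)c(OC)c(OC)c3Oc4cc(OC)c(OC)c(Oc5cc(OC)c(OC)c(OC)c5)c4)c(OC)c2 | intermediate
20 | methyl (2Z)-4-(Ar5-oxy)-3-(trimethylsilyloxy)but-2-enoate | COC(=O)/C=C(\O[Si](C)(C)C)COc1cc(OC)c(OC)c(OC)c1Oc2cc(OC)c(Oc3cc(OC)c(OC)c(OC)c3Oc4cc(OC)c(OC)c(Oc5cc(OC)c(OC)c(OC)c5)c4)c(OC)c2 | intermediate
21 | (1Z,3Z)-1-methoxy-4-(Ar5-oxy)-1,3-bis(trimethylsilyloxy)buta-1,3-diene | CO/C(O[Si](C)(C)C)=C/C(O[Si](C)(C)C)=C/Oc1cc(OC)c(OC)c(OC)c1Oc2cc(OC)c(Oc3cc(OC)c(OC)c(OC)c3Oc4cc(OC)c(OC)c(Oc5cc(OC)c(OC)c(OC)c5)c4)c(OC)c2 | intermediate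
22 | 2,4,6-trimethoxyphenol | COc1cc(OC)c(O)c(OC)c1 | starting material
23 | bromoacetaldehyde dimethyl acetal | COC(CBr)OC | starting material
24 | 2-(2,2-dimethoxyethoxy)-1,3,5-trimethoxybenzene | COC(COc1c(OC)cc(OC)cc1OC)OC | intermediate
25 | 1,3,5-trimethoxy-2-[(Z)-2-methoxyethenyloxy]benzene | CO/C=C\Oc1c(OC)cc(OC)cc1OC | intermediate
26 | trimethyl orthoformate | COC(OC)OC | starting material
27 | 1,1,3,3-tetramethoxy-2-(2,4,6-trimethoxyphenoxy)propane | COC(OC)C(Oc1c(OC)cc(OC)cc1OC)C(OC)OC | intermediate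
28 | methyl (2Z)-5,7,7-trimethoxy-4-(Ar5-oxy)-6-(2,4,6-trimethoxyphenoxy)-3-(trimethylsilyloxy)hept-2-enoate, diastereomer mixture | COC(=O)/C=C(\O[Si](C)(C)C)C(Oc1cc(OC)c(OC)c(OC)c1Oc2cc(OC)c(Oc3cc(OC)c(OC)c(OC)c3Oc4cc(OC)c(OC)c(Oc5cc(OC)c(OC)c(OC)c5)c4)c(OC)c2)C(OC)C(Oc6c(OC)cc(OC)cc6OC)C(OC)OC | intermediate (not isolated)
29 | methyl 4,6-dimethoxy-2-oxo-3-(Ar5-oxy)-5-(2,4,6-trimethoxyphenoxy)cyclohexane-1-carboxylate, diastereomer mixture | COC(=O)C1C(OC)C(Oc2c(OC)cc(OC)cc2OC)C(OC)C(Oc3cc(OC)c(OC)c(OC)c3Oc4cc(OC)c(Oc5cc(OC)c(OC)c(OC)c5Oc6cc(OC)c(OC)c(Oc7cc(OC)c(OC)c(OC)c7)c6)c(OC)c4)C1=O | intermediate (not isolated)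
30 | methyl 2-hydroxy-3-(Ar5-oxy)-5-(2,4,6-trimethoxyphenoxy)benzoate (heptamer salicylate) | COC(=O)c1cc(Oc2c(OC)cc(OC)cc2OC)cc(Oc3cc(OC)c(OC)c(OC)c3Oc4cc(OC)c(Oc5cc(OC)c(OC)c(OC)c5Oc6cc(OC)c(OC)c(Oc7cc(OC)c(OC)c(OC)c7)c6)c(OC)c4)c1O | intermediate
31 | 2-(hydroxymethyl)-6-(Ar5-oxy)-4-(2,4,6-trimethoxyphenoxy)phenol | OCc1cc(Oc2c(OC)cc(OC)cc2OC)cc(Oc3cc(OC)c(OC)c(OC)c3Oc4cc(OC)c(Oc5cc(OC)c(OC)c(OC)c5Oc6cc(OC)c(OC)c(Oc7cc(OC)c(OC)c(OC)c7)c6)c(OC)c4)c1O | intermediate
32 | 2-hydroxy-3-(Ar5-oxy)-5-(2,4,6-trimethoxyphenoxy)benzaldehyde | O=Cc1cc(Oc2c(OC)cc(OC)cc2OC)cc(Oc3cc(OC)c(OC)c(OC)c3Oc4cc(OC)c(Oc5cc(OC)c(OC)c(OC)c5Oc6cc(OC)c(OC)c(Oc7cc(OC)c(OC)c(OC)c7)c6)c(OC)c4)c1O | intermediate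
33 | 2-hydroxy-3-(Ar5-oxy)-5-(2,4,6-trimethoxyphenoxy)phenyl formate | O=COc1cc(Oc2c(OC)cc(OC)cc2OC)cc(Oc3cc(OC)c(OC)c(OC)c3Oc4cc(OC)c(Oc5cc(OC)c(OC)c(OC)c5Oc6cc(OC)c(OC)c(Oc7cc(OC)c(OC)c(OC)c7)c6)c(OC)c4)c1O | intermediate (not isolated)
34 | 3-(Ar5-oxy)-5-(2,4,6-trimethoxyphenoxy)benzene-1,2-diol | Oc1cc(Oc2c(OC)cc(OC)cc2OC)cc(Oc3cc(OC)c(OC)c(OC)c3Oc4cc(OC)c(Oc5cc(OC)c(OC)c(OC)c5Oc6cc(OC)c(OC)c(Oc7cc(OC)c(OC)c(OC)c7)c6)c(OC)c4)c1O | intermediate
35 | CNP0137585.0, 2-{3-[2-(4-{2-[3,4-dihydroxy-5-(3,4,5-trihydroxyphenoxy)phenoxy]-3,4,5-trihydroxyphenoxy}-3,5-dihydroxyphenoxy)-3,4,5-trihydroxyphenoxy]-4,5-dihydroxyphenoxy}benzene-1,3,5-triol | Oc1cc(O)c(Oc2cc(O)c(O)c(Oc3cc(O)c(O)c(O)c3Oc3cc(O)c(Oc4cc(O)c(O)c(O)c4Oc4cc(O)c(O)c(Oc5cc(O)c(O)c(O)c5)c4)c(O)c3)c2)c(O)c1 | target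

**Totals**
Total step count: 20. Longest linear sequence: 16 steps (steps 1, 2, 4–12 and 16–20, counted from 1).

**Steps most likely to fail**

Step 16. The ring closure is run on the most advanced material, and two processes could drain it: desilylation of the crude diene before the first C–C bond forms, and capture of the ionised acetal by the electron-rich arenes in competition with the enol ether. The fallback keeps the same two bonds but changes the electrophile and its activation. It sets out from 27, which partial hydrolysis (TsOH cat., one equivalent of water, THF) should convert into (2Z)-3-methoxy-2-(2,4,6-trimethoxyphenoxy)prop-2-enal F1. This β-methoxy enal is then condensed with diene 21 under TiCl4 in CH2Cl2 at −78 → 20 °C. A Mukaiyama aldol addition of the diene terminus to the aldehyde, vinylogous substitution of the methoxy group by the central carbon, and dehydration lead back to the route at 30.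

Step 6. Oxidative addition at the bromide flanked by two methoxy groups may be so slow that protodebromination of 11 and oxidative loss of phenol 10 take over. The fallback replaces the copper-catalysed coupling by a metal-free addition–elimination. Setting out from 10, the phenoxide (K2CO3, DMSO, 120 °C) attacks purchased 4-fluoro-3,5-dimethoxybenzaldehyde, whose fluoride is activated by the para formyl group and offers little steric resistance. The route is rejoined at 12, and no compound outside the list is made (F0).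

Step 20. Cleavage of sixteen methyl ethers may stop short on part of the material, and the free polyphenol may oxidise in air during isolation, so the product could be lost in an inseparable polar mixture. The fallback changes the isolation and not the cleavage. Setting out from 34, the crude BBr3 product is acetylated at once (Ac2O, pyridine, DMAP cat.) to the octadecaacetate of the target F2. This ester is stable, can be purified on silica and can be separated from incompletely demethylated material. Deacetylation with HCl in MeOH under argon then comes back to the route at 35.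

**Further compounds**
F1 | step 16 | (2Z)-3-methoxy-2-(2,4,6-trimethoxyphenoxy)prop-2-enal | CO/C=C(/C=O)Oc1c(OC)cc(OC)cc1OC
F0 | step 6 | none | none
F2 | step 20 | octadecaacetate of 35 (all eighteen hydroxyls as acetates) | CC(=O)Oc1cc(OC(C)=O)c(Oc2cc(OC(C)=O)c(OC(C)=O)c(Oc3cc(OC(C)=O)c(OC(C)=O)c(OC(C)=O)c3Oc3cc(OC(C)=O)c(Oc4cc(OC(C)=O)c(OC(C)=O)c(OC(C)=O)c4Oc4cc(OC(C)=O)c(OC(C)=O)c(Oc5cc(OC(C)=O)c(OC(C)=O)c(OC(C)=O)c5)c4)c(OC(C)=O)c3)c2)c(OC(C)=O)c1
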